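**Assumption:** compound 1, compound 15 and the simple reagents ((−)-Ipc2BOMe, TosMIC, (triisopropylsilyl)acetylene, propiolic acid, 1-chloro-N,N,2-trimethylprop-1-en-1-amine) are taken as purchasable; only substrates and skeleton starting materials are numbered.

## Retrosynthetic overview

1. Target 27 ⇐ twofold cis-semi-reduction of the 20-membered bis(enyne) diolide 26, so both inner Z-alkenes appear in the last step.
2. 26 ⇐ ring closure by intramolecular Sonogashira coupling of seco iodide 25 (C–C bond next to the methyl-bearing enoate), not by lactonisation.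
3. 25 ⇐ both ester bonds made intermolecularly at the vinyl-iodide stage, plus one intermolecular Sonogashira coupling; one alkynol is used twice (13 free, 14 C-silylated), with propiolic acid/NaI and (Z)-3-iodo-2-methylacrylic acid 19.
4. Alkynol ⇐ Brown (Z)-crotylboration of aldehyde 1 (sets both stereocentres), hydroboration → iodide → acetylide, then van Leusen oxazole.
5. Ring order: the two oxazoles first (step 8, fragment stage), the 20-membered ring in step 19.

## Route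

Step 1
Reactants: 1 3-[(4-methoxybenzyl)oxy]propanal
Product: 3 (3R,4R)-1-[(4-methoxybenzyl)oxy]-4-methylhex-5-en-3-ol, via diisopinocampheylborinate ester 2 (not isolated)
Conditions: cis-2-butene, KOtBu, nBuLi, THF, −78 → −45 °C; (−)-Ipc2BOMe, then BF3·OEt2, −78 °C; 1, −78 °C; NaOH, H2O2, rt
Reagents that add atoms: cis-2-butene C/C=C\C
Why: Brown asymmetric crotylboration, in which the (Z)-crotylborane from (−)-Ipc2BOMe reacts through a closed chair transition state on the Si face of the aldehyde, so the Z geometry gives the syn relationship and the pinene-derived ligands give the (3R,4R) configuration.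

Step 2
Reactants: 3 (3R,4R)-1-[(4-methoxybenzyl)oxy]-4-methylhex-5-en-3-ol
Product: 4 tert-butyl{[(3R,4R)-1-[(4-methoxybenzyl)oxy]-4-methylhex-5-en-3-yl]oxy}dimethylsilane
Conditions: TBSOTf, 2,6-lutidine, CH2Cl2, −78 → 0 °C
Reagents that add atoms: tert-butyldimethylsilyl triflate CC(C)(C)[Si](C)(C)OS(=O)(=O)C(F)(F)F
Why: Silyl ether formation with the reactive triflate and a hindered base protects the secondary alcohol for the organolithium, oxidation and K2CO3/MeOH steps that follow without touching either stereocentre.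

Step 3
Reactants: 4 tert-butyl{[(3R,4R)-1-[(4-methoxybenzyl)oxy]-4-methylhex-5-en-3-yl]oxy}dimethylsilane
Product: 6 (3R,4R)-4-[(tert-butyldimethylsilyl)oxy]-6-[(4-methoxybenzyl)oxy]-3-methylhexan-1-ol, via B-alkyl-9-BBN adduct 5 (not isolated)
Conditions: 9-BBN, THF, 0 °C → rt; NaOH, H2O2, 0 °C → rt
Reagents that add atoms: hydrogen peroxide OO
Why: Hydroboration–oxidation with the bulky borane 9-BBN is fully anti-Markovnikov on the monosubstituted alkene, and alkaline peroxide replaces boron by OH with both ethers intact.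

Step 4
Reactants: 6 (3R,4R)-4-[(tert-butyldimethylsilyl)oxy]-6-[(4-methoxybenzyl)oxy]-3-methylhexan-1-ol
Product: 7 tert-butyl{[(3R,4R)-6-iodo-1-[(4-methoxybenzyl)oxy]-4-methylhexan-3-yl]oxy}dimethylsilane
Conditions: I2, PPh3, imidazole, CH2Cl2, 0 °C → rt
Reagents that add atoms: iodine [I][I]
Why: Appel-type iodination converts the unhindered primary alcohol into the iodide under near-neutral conditions by SN2 at a non-stereogenic carbon.

Step 5
Reactants: 7 tert-butyl{[(3R,4R)-6-iodo-1-[(4-methoxybenzyl)oxy]-4-methylhexan-3-yl]oxy}dimethylsilane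
Product: 8 tert-butyl{[(3R,4R)-1-[(4-methoxybenzyl)oxy]-4-methyl-8-(triisopropylsilyl)oct-7-yn-3-yl]oxy}dimethylsilane
Conditions: (triisopropylsilyl)acetylene, nBuLi, THF, −78 → 0 °C; then 7, DMPU, 0 °C → rt
Reagents that add atoms: (triisopropylsilyl)acetylene C#C[Si](C(C)C)(C(C)C)C(C)C
Why: SN2 alkylation of a lithium acetylide with the unbranched primary iodide installs the two alkyne carbons, and it is run before the oxazole exists because the acidic oxazole C2–H would quench an acetylide.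

Step 6
Reactants: 8 tert-butyl{[(3R,4R)-1-[(4-methoxybenzyl)oxy]-4-methyl-8-(triisopropylsilyl)oct-7-yn-3-yl]oxy}dimethylsilane
Product: 9 (3R,4R)-3-[(tert-butyldimethylsilyl)oxy]-4-methyl-8-(triisopropylsilyl)oct-7-yn-1-ol
Conditions: DDQ, CH2Cl2/pH 7 buffer, 0 °C
Reagents that add atoms: none
Why: Oxidative PMB ether cleavage with DDQ proceeds by hydride abstraction from the electron-rich benzylic position and leaves the silyl ether and the silylalkyne alone.

Step 7
Reactants: 9 (3R,4R)-3-[(tert-butyldimethylsilyl)oxy]-4-methyl-8-(triisopropylsilyl)oct-7-yn-1-ol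
Product: 10 (3R,4R)-3-[(tert-butyldimethylsilyl)oxy]-4-methyl-8-(triisopropylsilyl)oct-7-ynal
Conditions: Dess–Martin periodinane, CH2Cl2, 0 °C → rt
Reagents that add atoms: none
Why: Dess–Martin oxidation gives the β-silyloxy aldehyde under non-basic conditions, so β-elimination of the silyloxy group is avoided.

Step 8
Reactants: 10 (3R,4R)-3-[(tert-butyldimethylsilyl)oxy]-4-methyl-8-(triisopropylsilyl)oct-7-ynal
Product: 12 5-[(2R,3R)-2-[(tert-butyldimethylsilyl)oxy]-3-methyl-7-(triisopropylsilyl)hept-6-yn-1-yl]-1,3-oxazole, via 4-tosyl-4,5-dihydrooxazole adduct 11 (not isolated)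
Conditions: TosMIC, K2CO3, MeOH, 65 °C
Reagents that add atoms: TosMIC (p-toluenesulfonylmethyl isocyanide) Cc1ccc(cc1)S(=O)(=O)C[N+]#[C-]
Why: van Leusen oxazole synthesis, in which deprotonated TosMIC adds to the aldehyde, the alkoxide closes onto the isocyanide carbon and loss of sulfinate aromatises to the 5-substituted oxazole, while the C-TIPS group survives K2CO3/MeOH.

Step 9
Reactants: 12 5-[(2R,3R)-2-[(tert-butyldimethylsilyl)oxy]-3-methyl-7-(triisopropylsilyl)hept-6-yn-1-yl]-1,3-oxazole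
Product: 13 (2R,3R)-3-methyl-1-(1,3-oxazol-5-yl)hept-6-yn-2-ol
Conditions: TBAF (3 equiv), THF, 0 °C → rt
Reagents that add atoms: none
Why: Fluoride-mediated desilylation removes both the O-TBS and the C-TIPS group, driven by the strong Si–F bond, with no effect on the oxazole or the stereocentres.

Step 10
Reactants: 12 5-[(2R,3R)-2-[(tert-butyldimethylsilyl)oxy]-3-methyl-7-(triisopropylsilyl)hept-6-yn-1-yl]-1,3-oxazole
Product: 14 (2R,3R)-3-methyl-1-(1,3-oxazol-5-yl)-7-(triisopropylsilyl)hept-6-yn-2-ol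
Conditions: CSA (1.1 equiv), MeOH/CH2Cl2 (1:1), rt
Reagents that add atoms: none
Why: Acid-catalysed methanolysis cleaves only the silyl ether because the alkynyl C–Si bond is stable to Brønsted acid, which differentiates the two copies of the alkynol.

Step 11
Reactants: 15 prop-2-yn-1-ol
Product: 17 (Z)-3-iodo-2-methylprop-2-en-1-ol, via chelated alkenylmagnesium alkoxide 16 (not isolated)
Conditions: MeMgBr (3 equiv), CuI (10 mol %), THF, −20 °C → rt; then I2, −78 → 0 °C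
Reagents that add atoms: methylmagnesium bromide C[Mg]Br; iodine [I][I]
Why: Copper-catalysed anti-carbomagnesiation of propargyl alcohol (Duboudin reaction) gives a five-membered alkenylmagnesium chelate, so iodinolysis with retention puts iodine cis to CH2OH and fixes the Z geometry.

Step 12
Reactants: 17 (Z)-3-iodo-2-methylprop-2-en-1-ol
Product: 18 (Z)-3-iodo-2-methylprop-2-enal
Conditions: MnO2 (15 equiv), CH2Cl2, rt, dark
Reagents that add atoms: none
Why: Allylic oxidation with MnO2 is selective for the allylic alcohol and runs under neutral conditions that keep the Z-iodoalkene geometry.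

Step 13
Reactants: 18 (Z)-3-iodo-2-methylprop-2-enal
Product: 19 (Z)-3-iodo-2-methylprop-2-enoic acid
Conditions: NaClO2, NaH2PO4, 2-methyl-2-butene, tBuOH/H2O, 0 °C → rt
Reagents that add atoms: sodium chlorite [Na+].[O-]Cl=O
Why: Pinnick oxidation converts the enal into the acid with buffered chlorite, and the alkene scavenger removes HOCl so the vinyl iodide and its geometry are preserved.

Step 14
Reactants: 14 (2R,3R)-3-methyl-1-(1,3-oxazol-5-yl)-7-(triisopropylsilyl)hept-6-yn-2-ol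
Product: 20 (2R,3R)-3-methyl-1-(1,3-oxazol-5-yl)-7-(triisopropylsilyl)hept-6-yn-2-yl prop-2-ynoate
Conditions: propiolic acid, DCC, DMAP (5 mol %), CH2Cl2, −20 → 0 °C
Reagents that add atoms: propiolic acid C#CC(=O)O
Why: Steglich esterification at low temperature acylates the secondary alcohol with the small propiolic acid with retention at the carbinol carbon, since the C–O bond of the alcohol is not broken.

Step 15
Reactants: 20 (2R,3R)-3-methyl-1-(1,3-oxazol-5-yl)-7-(triisopropylsilyl)hept-6-yn-2-yl prop-2-ynoate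
Product: 21 (2R,3R)-3-methyl-1-(1,3-oxazol-5-yl)-7-(triisopropylsilyl)hept-6-yn-2-yl (Z)-3-iodoprop-2-enoate
Conditions: NaI, AcOH, 70 °C
Reagents that add atoms: sodium iodide [Na+].[I-]
Why: Hydroiodination of the ynoate by conjugate addition of iodide and anti protonation in AcOH gives the (Z)-3-iodoacrylate selectively, the unactivated silylalkyne being inert.

Step 16
Reactants: 21 (2R,3R)-3-methyl-1-(1,3-oxazol-5-yl)-7-(triisopropylsilyl)hept-6-yn-2-yl (Z)-3-iodoprop-2-enoate; 13 (2R,3R)-3-methyl-1-(1,3-oxazol-5-yl)hept-6-yn-2-ol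
Product: 22 (2R,3R)-3-methyl-1-(1,3-oxazol-5-yl)-7-(triisopropylsilyl)hept-6-yn-2-yl (2Z,8R,9R)-9-hydroxy-8-methyl-10-(1,3-oxazol-5-yl)dec-2-en-4-ynoate
Conditions: PdCl2(PPh3)2 (5 mol %), CuI (10 mol %), iPr2NH, degassed THF, rt
Reagents that add atoms: none
Why: Sonogashira coupling of the (Z)-β-iodoacrylate with the terminal alkyne of 13 proceeds at room temperature with retention of alkene geometry and tolerates the free alcohol and both oxazoles.

Step 17
Reactants: 22 (2R,3R)-3-methyl-1-(1,3-oxazol-5-yl)-7-(triisopropylsilyl)hept-6-yn-2-yl (2Z,8R,9R)-9-hydroxy-8-methyl-10-(1,3-oxazol-5-yl)dec-2-en-4-ynoate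
Product: 23 (2R,3R)-3-methyl-1-(1,3-oxazol-5-yl)hept-6-yn-2-yl (2Z,8R,9R)-9-hydroxy-8-methyl-10-(1,3-oxazol-5-yl)dec-2-en-4-ynoate
Conditions: TBAF (1.2 equiv), THF, 0 °C
Reagents that add atoms: none
Why: Fluoride-mediated protodesilylation of the alkynylsilane at 0 °C frees the second terminal alkyne while the ester and the Z-enyne are left untouched.

Step 18
Reactants: 19 (Z)-3-iodo-2-methylprop-2-enoic acid; 23 (2R,3R)-3-methyl-1-(1,3-oxazol-5-yl)hept-6-yn-2-yl (2Z,8R,9R)-9-hydroxy-8-methyl-10-(1,3-oxazol-5-yl)dec-2-en-4-ynoate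
Product: 25 (2R,3R)-3-methyl-1-(1,3-oxazol-5-yl)hept-6-yn-2-yl (2Z,8R,9R)-9-{[(Z)-3-iodo-2-methylprop-2-enoyl]oxy}-8-methyl-10-(1,3-oxazol-5-yl)dec-2-en-4-ynoate, via (Z)-3-iodo-2-methylprop-2-enoyl chloride 24 (not isolated)
Conditions: 19, 1-chloro-N,N,2-trimethylprop-1-en-1-amine, CH2Cl2, 0 °C → rt; then 23, pyridine, CH2Cl2, 0 °C → rt
Reagents that add atoms: none
Why: Acylation of the secondary alcohol with an acid chloride generated under neutral conditions (Ghosez reagent) avoids the nucleophilic catalysts that isomerise β-iodoacrylates, so the Z geometry is carried into the ester.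

Step 19
Reactants: 25 (2R,3R)-3-methyl-1-(1,3-oxazol-5-yl)hept-6-yn-2-yl (2Z,8R,9R)-9-{[(Z)-3-iodo-2-methylprop-2-enoyl]oxy}-8-methyl-10-(1,3-oxazol-5-yl)dec-2-en-4-ynoate
Product: 26 (3Z,9R,10R,13Z,19R,20R)-3,9,19-trimethyl-10,20-bis(1,3-oxazol-5-ylmethyl)-1,11-dioxacycloicosa-3,13-diene-5,15-diyne-2,12-dione
Conditions: Pd(PPh3)4 (20 mol %), CuI (40 mol %), iPr2NH, degassed THF, 25 added over 12 h to 1 mM final concentration, rt
Reagents that add atoms: none
Why: Intramolecular Sonogashira coupling under high dilution closes the 20-membered ring by joining the terminal alkyne to the (Z)-vinyl iodide with retention of geometry, so no activated (Z)-enoic acid and no lactonisation is needed.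

Step 20
Reactants: 26 (3Z,9R,10R,13Z,19R,20R)-3,9,19-trimethyl-10,20-bis(1,3-oxazol-5-ylmethyl)-1,11-dioxacycloicosa-3,13-diene-5,15-diyne-2,12-dione
Product: 27 (3Z,5Z,9R,10R,13Z,15Z,19R,20R)-3,9,19-trimethyl-10,20-bis(1,3-oxazol-5-ylmethyl)-1,11-dioxacycloicosa-3,5,13,15-tetraene-2,12-dione
Conditions: Zn dust activated with Cu(OAc)2 and AgNO3, MeOH/H2O (1:1), 40 °C, dark
Reagents that add atoms: none
Why: Boland reduction, in which activated zinc reduces only the two conjugated alkynes and delivers both hydrogens cis on the metal surface, giving the two (2Z,4Z)-dienoates without touching the esters, oxazoles or stereocentres.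

## Compound list

1 | 3-[(4-methoxybenzyl)oxy]propanal | O=CCCOCc1ccc(OC)cc1 | starting material
2 | (3R,4R)-1-[(4-methoxybenzyl)oxy]-4-methylhex-5-en-3-yl diisopinocampheylborinate (Ipc groups from (+)-α-pinene; not isolated) | C=C[C@@H](C)[C@@H](CCOCc1ccc(OC)cc1)OB([C@@H]1C[C@@H]2C[C@H]([C@H]1C)C2(C)C)[C@@H]1C[C@@H]2C[C@H]([C@H]1C)C2(C)C | intermediate
3 | (3R,4R)-1-[(4-methoxybenzyl)oxy]-4-methylhex-5-en-3-ol | C=C[C@@H](C)[C@@H](CCOCc1ccc(OC)cc1)O | intermediate
4 | tert-butyl{[(3R,4R)-1-[(4-methoxybenzyl)oxy]-4-methylhex-5-en-3-yl]oxy}dimethylsilane | C=C[C@@H](C)[C@@H](CCOCc1ccc(OC)cc1)O[Si](C)(C)C(C)(C)C | intermediate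
5 | 9-{(3R,4R)-4-[(tert-butyldimethylsilyl)oxy]-6-[(4-methoxybenzyl)oxy]-3-methylhexyl}-9-borabicyclo[3.3.1]nonane (not isolated) | C(C[C@@H](C)[C@@H](CCOCc1ccc(OC)cc1)O[Si](C)(C)C(C)(C)C)B1C2CCCC1CCC2 | intermediate
6 | (3R,4R)-4-[(tert-butyldimethylsilyl)oxy]-6-[(4-methoxybenzyl)oxy]-3-methylhexan-1-ol | OCC[C@@H](C)[C@@H](CCOCc1ccc(OC)cc1)O[Si](C)(C)C(C)(C)C | intermediate
7 | tert-butyl{[(3R,4R)-6-iodo-1-[(4-methoxybenzyl)oxy]-4-methylhexan-3-yl]oxy}dimethylsilane | ICC[C@@H](C)[C@@H](CCOCc1ccc(OC)cc1)O[Si](C)(C)C(C)(C)C | intermediate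
8 | tert-butyl{[(3R,4R)-1-[(4-methoxybenzyl)oxy]-4-methyl-8-(triisopropylsilyl)oct-7-yn-3-yl]oxy}dimethylsilane | CC(C)[Si](C#CCC[C@@H](C)[C@@H](CCOCc1ccc(OC)cc1)O[Si](C)(C)C(C)(C)C)(C(C)C)C(C)C | intermediate
9 | (3R,4R)-3-[(tert-butyldimethylsilyl)oxy]-4-methyl-8-(triisopropylsilyl)oct-7-yn-1-ol | CC(C)[Si](C#CCC[C@@H](C)[C@@H](CCO)O[Si](C)(C)C(C)(C)C)(C(C)C)C(C)C | intermediate
10 | (3R,4R)-3-[(tert-butyldimethylsilyl)oxy]-4-methyl-8-(triisopropylsilyl)oct-7-ynal | CC(C)[Si](C#CCC[C@@H](C)[C@@H](CC=O)O[Si](C)(C)C(C)(C)C)(C(C)C)C(C)C | intermediate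
11 | 5-{(2R,3R)-2-[(tert-butyldimethylsilyl)oxy]-3-methyl-7-(triisopropylsilyl)hept-6-yn-1-yl}-4-tosyl-4,5-dihydro-1,3-oxazole (mixture at the two new ring carbons; not isolated) | CC(C)[Si](C#CCC[C@@H](C)[C@@H](CC1OC=NC1S(=O)(=O)c1ccc(C)cc1)O[Si](C)(C)C(C)(C)C)(C(C)C)C(C)C | intermediate
12 | 5-[(2R,3R)-2-[(tert-butyldimethylsilyl)oxy]-3-methyl-7-(triisopropylsilyl)hept-6-yn-1-yl]-1,3-oxazole | CC(C)[Si](C#CCC[C@@H](C)[C@@H](Cc1cnco1)O[Si](C)(C)C(C)(C)C)(C(C)C)C(C)C | intermediate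
13 | (2R,3R)-3-methyl-1-(1,3-oxazol-5-yl)hept-6-yn-2-ol | C#CCC[C@@H](C)[C@@H](Cc1cnco1)O | intermediate
14 | (2R,3R)-3-methyl-1-(1,3-oxazol-5-yl)-7-(triisopropylsilyl)hept-6-yn-2-ol | CC(C)[Si](C#CCC[C@@H](C)[C@@H](Cc1cnco1)O)(C(C)C)C(C)C | intermediate
15 | prop-2-yn-1-ol (propargyl alcohol) | C#CCO | starting material
16 | bromomagnesium (Z)-3-(bromomagnesio)-2-methylprop-2-en-1-olate (chelate; not isolated) | Br[Mg]/C=C(/C)CO[Mg]Br | intermediate
17 | (Z)-3-iodo-2-methylprop-2-en-1-ol | I/C=C(/C)CO | intermediate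
18 | (Z)-3-iodo-2-methylprop-2-enal | I/C=C(/C)C=O | intermediate
19 | (Z)-3-iodo-2-methylprop-2-enoic acid | I/C=C(/C)C(=O)O | intermediate
20 | (2R,3R)-3-methyl-1-(1,3-oxazol-5-yl)-7-(triisopropylsilyl)hept-6-yn-2-yl prop-2-ynoate | CC(C)[Si](C#CCC[C@@H](C)[C@@H](Cc1cnco1)OC(=O)C#C)(C(C)C)C(C)C | intermediate
21 | (2R,3R)-3-methyl-1-(1,3-oxazol-5-yl)-7-(triisopropylsilyl)hept-6-yn-2-yl (Z)-3-iodoprop-2-enoate | CC(C)[Si](C#CCC[C@@H](C)[C@@H](Cc1cnco1)OC(=O)/C=C\I)(C(C)C)C(C)C | intermediate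
22 | (2R,3R)-3-methyl-1-(1,3-oxazol-5-yl)-7-(triisopropylsilyl)hept-6-yn-2-yl (2Z,8R,9R)-9-hydroxy-8-methyl-10-(1,3-oxazol-5-yl)dec-2-en-4-ynoate | CC(C)[Si](C#CCC[C@@H](C)[C@@H](Cc1cnco1)OC(=O)/C=C\C#CCC[C@@H](C)[C@@H](Cc1cnco1)O)(C(C)C)C(C)C | intermediate
23 | (2R,3R)-3-methyl-1-(1,3-oxazol-5-yl)hept-6-yn-2-yl (2Z,8R,9R)-9-hydroxy-8-methyl-10-(1,3-oxazol-5-yl)dec-2-en-4-ynoate | C#CCC[C@@H](C)[C@@H](Cc1cnco1)OC(=O)/C=C\C#CCC[C@@H](C)[C@@H](Cc1cnco1)O | intermediate
24 | (Z)-3-iodo-2-methylprop-2-enoyl chloride (not isolated) | I/C=C(/C)C(=O)Cl | intermediate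
25 | (2R,3R)-3-methyl-1-(1,3-oxazol-5-yl)hept-6-yn-2-yl (2Z,8R,9R)-9-{[(Z)-3-iodo-2-methylprop-2-enoyl]oxy}-8-methyl-10-(1,3-oxazol-5-yl)dec-2-en-4-ynoate | C#CCC[C@@H](C)[C@@H](Cc1cnco1)OC(=O)/C=C\C#CCC[C@@H](C)[C@@H](Cc1cnco1)OC(=O)/C(C)=C\I | intermediate
26 | (3Z,9R,10R,13Z,19R,20R)-3,9,19-trimethyl-10,20-bis(1,3-oxazol-5-ylmethyl)-1,11-dioxacycloicosa-3,13-diene-5,15-diyne-2,12-dione | C/C1=C/C#CCC[C@@H](C)[C@@H](Cc2cnco2)OC(=O)/C=C\C#CCC[C@@H](C)[C@@H](Cc2cnco2)OC1=O | intermediate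
27 | (3Z,5Z,9R,10R,13Z,15Z,19R,20R)-3,9,19-trimethyl-10,20-bis(1,3-oxazol-5-ylmethyl)-1,11-dioxacycloicosa-3,5,13,15-tetraene-2,12-dione (CNP0128396.1) | C/C1=C/C=C\CC[C@@H](C)[C@@H](Cc2cnco2)OC(=O)/C=C\C=C/CC[C@@H](C)[C@@H](Cc2cnco2)OC1=O | target

## Step count and risks

Total step count: 20. Longest linear sequence: 16 steps (steps 1–8, 10, 14–20).

**Step 19 (macrocyclic Sonogashira coupling).** Oligomerisation, alkyne homocoupling or slow oxidative addition of the trisubstituted iodide could erode the yield. The fallback makes the C–C bond intermolecularly and closes the ring at the ester instead; it sets out from 23 (with acid 19) and comes back to the route at 26. Acid chloride 24 is quenched with 2-(trimethylsilyl)ethanol and pyridine to give 2-(trimethylsilyl)ethyl (Z)-3-iodo-2-methylprop-2-enoate F1. Sonogashira coupling of this iodide with 23 (PdCl2(PPh3)2, CuI, iPr2NH, THF) gives the 2-(trimethylsilyl)ethyl ester of the open-chain bis(enyne) hydroxy acid F2. TBAF removes the silylethyl group to give the bis(enyne) seco acid F3, and Yamaguchi macrolactonisation (2,4,6-trichlorobenzoyl chloride, Et3N, then DMAP, toluene, high dilution) gives 26, from which step 20 follows.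

**Step 20 (twofold semi-reduction on the macrocycle).** Incomplete or unequal reduction of the two enynes, over-reduction or Z-to-E drift in the ring would give inseparable mixtures. The fallback unveils the dienes one at a time, the first on an open-chain compound where the reduction is easier to drive and purify; it sets out from 22 and comes back at 27. Zn activated with Cu(OAc)2 and AgNO3 reduces only the conjugated enynoate of 22 to give the C-silylated (2Z,4Z)-dienoate alcohol F4. TBAF then gives the terminal alkyne dienoate alcohol F5, and acylation with 24 as in step 18 gives the dienoate seco iodide F6. Sonogashira macrocyclisation as in step 19 gives the macrocyclic enyne–diene diolide F7, and a single activated-zinc reduction of the one remaining enyne gives 27.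

**Step 8 (van Leusen oxazole synthesis on a β-silyloxy aldehyde).** K2CO3 in hot MeOH may eliminate the β-silyloxy group to an enal before TosMIC adds. The fallback builds the oxazole from the ester oxidation level by a Schöllkopf reaction; it sets out from 10 and comes back at 12. Pinnick oxidation of 10 gives (3R,4R)-3-[(tert-butyldimethylsilyl)oxy]-4-methyl-8-(triisopropylsilyl)oct-7-ynoic acid F8, and TMSCHN2 in MeOH/toluene gives methyl (3R,4R)-3-[(tert-butyldimethylsilyl)oxy]-4-methyl-8-(triisopropylsilyl)oct-7-ynoate F9. Lithiomethyl isocyanide (from methyl isocyanide and nBuLi, 2.2 equiv, THF, −78 °C, then AcOH) acylates at the ester carbonyl, and the resulting α-isocyano ketone enol closes to the 5-substituted oxazole 12.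

## Further compounds

F1 | step 19 | 2-(trimethylsilyl)ethyl (Z)-3-iodo-2-methylprop-2-enoate | C[Si](C)(C)CCOC(=O)/C(C)=C\I
F2 | step 19 | 2-(trimethylsilyl)ethyl (2Z,8R,9R)-9-{[(2Z,8R,9R)-9-hydroxy-8-methyl-10-(1,3-oxazol-5-yl)dec-2-en-4-ynoyl]oxy}-2,8-dimethyl-10-(1,3-oxazol-5-yl)dec-2-en-4-ynoate | C[Si](C)(C)CCOC(=O)/C(C)=C\C#CCC[C@@H](C)[C@@H](Cc1cnco1)OC(=O)/C=C\C#CCC[C@@H](C)[C@@H](Cc1cnco1)O
F3 | step 19 | (2Z,8R,9R)-9-{[(2Z,8R,9R)-9-hydroxy-8-methyl-10-(1,3-oxazol-5-yl)dec-2-en-4-ynoyl]oxy}-2,8-dimethyl-10-(1,3-oxazol-5-yl)dec-2-en-4-ynoic acid | OC(=O)/C(C)=C\C#CCC[C@@H](C)[C@@H](Cc1cnco1)OC(=O)/C=C\C#CCC[C@@H](C)[C@@H](Cc1cnco1)O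
F4 | step 20 | (2R,3R)-3-methyl-1-(1,3-oxazol-5-yl)-7-(triisopropylsilyl)hept-6-yn-2-yl (2Z,4Z,8R,9R)-9-hydroxy-8-methyl-10-(1,3-oxazol-5-yl)deca-2,4-dienoate | CC(C)[Si](C#CCC[C@@H](C)[C@@H](Cc1cnco1)OC(=O)/C=C\C=C/CC[C@@H](C)[C@@H](Cc1cnco1)O)(C(C)C)C(C)C
F5 | step 20 | (2R,3R)-3-methyl-1-(1,3-oxazol-5-yl)hept-6-yn-2-yl (2Z,4Z,8R,9R)-9-hydroxy-8-methyl-10-(1,3-oxazol-5-yl)deca-2,4-dienoate | C#CCC[C@@H](C)[C@@H](Cc1cnco1)OC(=O)/C=C\C=C/CC[C@@H](C)[C@@H](Cc1cnco1)O
F6 | step 20 | (2R,3R)-3-methyl-1-(1,3-oxazol-5-yl)hept-6-yn-2-yl (2Z,4Z,8R,9R)-9-{[(Z)-3-iodo-2-methylprop-2-enoyl]oxy}-8-methyl-10-(1,3-oxazol-5-yl)deca-2,4-dienoate | C#CCC[C@@H](C)[C@@H](Cc1cnco1)OC(=O)/C=C\C=C/CC[C@@H](C)[C@@H](Cc1cnco1)OC(=O)/C(C)=C\I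
F7 | step 20 | (3Z,9R,10R,13Z,15Z,19R,20R)-3,9,19-trimethyl-10,20-bis(1,3-oxazol-5-ylmethyl)-1,11-dioxacycloicosa-3,13,15-trien-5-yne-2,12-dione | C/C1=C/C#CCC[C@@H](C)[C@@H](Cc2cnco2)OC(=O)/C=C\C=C/CC[C@@H](C)[C@@H](Cc2cnco2)OC1=O
F8 | step 8 | (3R,4R)-3-[(tert-butyldimethylsilyl)oxy]-4-methyl-8-(triisopropylsilyl)oct-7-ynoic acid | CC(C)[Si](C#CCC[C@@H](C)[C@@H](CC(=O)O)O[Si](C)(C)C(C)(C)C)(C(C)C)C(C)C
F9 | step 8 | methyl (3R,4R)-3-[(tert-butyldimethylsilyl)oxy]-4-methyl-8-(triisopropylsilyl)oct-7-ynoate | CC(C)[Si](C#CCC[C@@H](C)[C@@H](CC(=O)OC)O[Si](C)(C)C(C)(C)C)(C(C)C)C(C)C
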